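Ring A of the flavan unit is disconnected at C8a–C4a and C5–C6. Ring A (C4a, C5, C6, C7, C8, C8a) is a phloroglucinol in which only C8 bears hydrogen and only the oxygen on C8a (O1) belongs to the pyran ring. A thermal benzannulation joins a 2-substituted 3-silyloxycyclobutenone (C6–C7–C8–C8a, carrying the complete open-chain unit with ring D) to a silyloxyalkyne (C4a–C5, carrying C4–C3–C2 and ring B). In one operation it builds ring A with C6 and C4a substituted, C5–O and C7–O silylated and the C8a hydroxyl alone free. Mitsunobu closure of O1 onto C2 and deprotection then give the target.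

Key step: step 15

Remarks on the chemistry: flavan numbering (O1, C2–C4, C4a–C8a, ring B on C2) is used for the lower unit, and ring D is the phloroglucinol ring of the open-chain unit. Ketene is taken as a gas from a ketene generator (acetone pyrolysis). 3,4-Bis(benzyloxy)benzaldehyde and (R)-4-benzyloxazolidin-2-one are bought as such.

**Cyclobutenone fragment (steps 1–8)**

Step 1
Reactants: 1 2,4,6-trihydroxybenzaldehyde
Product: 2 2,4,6-tris(benzyloxy)benzaldehyde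
Conditions: BnBr (3.6 equiv), K2CO3 (4 equiv), DMF, 60 °C
Reagents that add atoms: benzyl bromide (BrCc1ccccc1)
Why: Williamson etherification of the three phenols; the formyl group lowers ring nucleophilicity, so O-alkylation should outrun C-benzylation.

Step 2
Reactants: 2 2,4,6-tris(benzyloxy)benzaldehyde
Product: 4 2-[2,4,6-tris(benzyloxy)phenyl]acetaldehyde, via enol ether 3 (not isolated)
Conditions: Ph3P(CH2OMe)Cl, KOt-Bu, THF, 0 °C → rt; then 2 M HCl, THF, rt
Reagents that add atoms: (methoxymethyl)triphenylphosphonium chloride (COC[P+](c1ccccc1)(c1ccccc1)c1ccccc1.[Cl-]); water (O)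
Why: Wittig methoxymethylenation followed by acid hydrolysis of the enol ether is the standard one-carbon homologation of an aryl aldehyde to an arylacetaldehyde.

Step 3
Reactants: 5 3,4-bis(benzyloxy)benzaldehyde
Product: 6 rac-1-[3,4-bis(benzyloxy)phenyl]prop-2-yn-1-ol
Conditions: HC≡CMgBr, THF, 0 °C; aq. NH4Cl
Reagents that add atoms: ethynylmagnesium bromide (C#C[Mg]Br)
Why: Grignard 1,2-addition to a non-enolisable aldehyde; the racemate is resolved in the next step.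

Step 4
Reactants: 6 rac-1-[3,4-bis(benzyloxy)phenyl]prop-2-yn-1-ol
Product: 7 (R)-1-[3,4-bis(benzyloxy)phenyl]prop-2-yn-1-yl acetate
Conditions: Novozym 435 (immobilised Candida antarctica lipase B), vinyl acetate, t-BuOMe, 40 °C, stopped near half conversion
Reagents that add atoms: vinyl acetate (CC(=O)OC=C)
Why: Lipase-catalysed kinetic resolution by transesterification; by the empirical size rule for secondary alcohols the enantiomer with the small ethynyl group in the medium pocket, (R)-6, should be acetylated, so the stereocentre of 7 is set by enzyme selection and the ester is directly the leaving group needed next.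

Step 5
Reactants: 4 2-[2,4,6-tris(benzyloxy)phenyl]acetaldehyde; 7 (R)-1-[3,4-bis(benzyloxy)phenyl]prop-2-yn-1-yl acetate
Product: 8 (2S,3S)-3-[3,4-bis(benzyloxy)phenyl]-1-[2,4,6-tris(benzyloxy)phenyl]pent-4-yn-2-ol
Conditions: Pd(OAc)2 (5 mol %), PPh3 (5 mol %), Et2Zn (3 equiv), THF, −20 → 0 °C; aq. NH4Cl
Reagents that add atoms: none
Why: Palladium-catalysed zinc-mediated umpolung propargylation: anti SN2′ oxidative addition of zerovalent palladium to 7, transmetalation to an allenylzinc and addition to 4 through a cyclic SE2′ transition state should replace the acetate with net inversion, turning the (R) centre of 7 into C3 (S), and place the new C2 hydroxyl (S) anti to the aryl group.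

Step 6
Reactants: 8 (2S,3S)-3-[3,4-bis(benzyloxy)phenyl]-1-[2,4,6-tris(benzyloxy)phenyl]pent-4-yn-2-ol
Product: 9 (3S,4S)-3-[3,4-bis(benzyloxy)phenyl]-4-(tert-butyldimethylsilyloxy)-5-[2,4,6-tris(benzyloxy)phenyl]pent-1-yne
Conditions: TBSOTf, 2,6-lutidine, CH2Cl2, −78 → 0 °C
Reagents that add atoms: tert-butyldimethylsilyl triflate (CC(C)(C)[Si](C)(C)OS(=O)(=O)C(F)(F)F)
Why: Silylation of a hindered secondary alcohol with a silyl triflate and a non-nucleophilic base; no strong base touches the benzylic propargylic C–H, and this silyl ether later leaves together with the aryl silyl ethers.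

Step 7
Reactants: 9 (3S,4S)-3-[3,4-bis(benzyloxy)phenyl]-4-(tert-butyldimethylsilyloxy)-5-[2,4,6-tris(benzyloxy)phenyl]pent-1-yne
Product: 12 (3R,4S)-3-[3,4-bis(benzyloxy)phenyl]-4-(tert-butyldimethylsilyloxy)-5-[2,4,6-tris(benzyloxy)phenyl]-1-(triisopropylsilyloxy)pent-1-yne, via lithium acetylide 10 (not isolated), via lithium ynolate 11 (not isolated)
Conditions: n-BuLi (1.0 equiv), THF, −78 °C; t-BuOOLi (from t-BuOOH and LiN(SiMe3)2), THF, −78 → 0 °C; TIPSOTf, −78 → 0 °C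
Reagents that add atoms: tert-butyl hydroperoxide (CC(C)(C)OO); triisopropylsilyl triflate (CC(C)[Si](OS(=O)(=O)C(F)(F)F)(C(C)C)C(C)C)
Why: Electrophilic oxygen transfer from lithium tert-butyl peroxide to the acetylide gives the ynolate, which the bulky silyl triflate traps on oxygen (acetylide oxidation–O-silylation); one equivalent of base at −78 °C removes only the alkyne proton, so C3 should not epimerise (its descriptor changes only because the oxygenated alkyne now outranks the aryl group).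

Step 8
Reactants: 12 (3R,4S)-3-[3,4-bis(benzyloxy)phenyl]-4-(tert-butyldimethylsilyloxy)-5-[2,4,6-tris(benzyloxy)phenyl]-1-(triisopropylsilyloxy)pent-1-yne
Product: 13 2-{(1R,2S)-1-[3,4-bis(benzyloxy)phenyl]-2-(tert-butyldimethylsilyloxy)-3-[2,4,6-tris(benzyloxy)phenyl]propyl}-3-(triisopropylsilyloxy)cyclobut-2-en-1-one
Conditions: ketene (gas, excess), CH2Cl2, 0 °C → rt
Reagents that add atoms: ketene (C=C=O)
Why: [2+2] cycloaddition of ketene with an electron-rich silyloxyalkyne; the alkyne carbon remote from oxygen bonds to the ketene carbonyl carbon, which places the side chain on C2 and the silyloxy group on C3 of the cyclobutenone.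

**Silyloxyalkyne fragment (steps 9–14)**

Step 9
Reactants: 14 (R)-4-benzyloxazolidin-2-one
Product: 15 (R)-4-benzyl-3-[2-(benzyloxy)acetyl]oxazolidin-2-one
Conditions: BnOCH2COCl, Et3N, DMAP (cat.), CH2Cl2, 0 °C → rt
Reagents that add atoms: (benzyloxy)acetyl chloride (O=C(Cl)COCc1ccccc1)
Why: N-acylation of the oxazolidinone under nucleophilic catalysis.

Step 10
Reactants: 15 (R)-4-benzyl-3-[2-(benzyloxy)acetyl]oxazolidin-2-one; 5 3,4-bis(benzyloxy)benzaldehyde
Product: 17 (4R)-4-benzyl-3-{(2R,3S)-2-(benzyloxy)-3-[3,4-bis(benzyloxy)phenyl]-3-hydroxypropanoyl}oxazolidin-2-one, via boron enolate 16 (not isolated)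
Conditions: Bu2BOTf, Et3N, CH2Cl2, −78 → 0 °C; 5, −78 → 0 °C; pH 7 buffer, MeOH, H2O2
Reagents that add atoms: none
Why: Evans syn-glycolate aldol: the (Z)-boron enolate reacts through a Zimmerman–Traxler chair on the face away from the auxiliary benzyl group, setting C2′ (R) and C3′ (S) syn and delivering the future C3 oxygen already benzylated and the future C2 oxygen free.

Step 11
Reactants: 17 (4R)-4-benzyl-3-{(2R,3S)-2-(benzyloxy)-3-[3,4-bis(benzyloxy)phenyl]-3-hydroxypropanoyl}oxazolidin-2-one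
Product: 18 (4R)-4-benzyl-3-{(2R,3S)-2-(benzyloxy)-3-[3,4-bis(benzyloxy)phenyl]-3-(triethylsilyloxy)propanoyl}oxazolidin-2-one
Conditions: TESCl, imidazole, DMF, rt
Reagents that add atoms: chlorotriethylsilane (CC[Si](Cl)(CC)CC)
Why: Imidazole-promoted silylation of the secondary alcohol; the triethylsilyl group is chosen because it can later be removed in the presence of the other silyl ethers.

Step 12
Reactants: 18 (4R)-4-benzyl-3-{(2R,3S)-2-(benzyloxy)-3-[3,4-bis(benzyloxy)phenyl]-3-(triethylsilyloxy)propanoyl}oxazolidin-2-one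
Product: 19 (2S,3S)-2-(benzyloxy)-3-[3,4-bis(benzyloxy)phenyl]-3-(triethylsilyloxy)propan-1-ol
Conditions: LiBH4, MeOH (1 equiv), Et2O, 0 °C
Reagents that add atoms: none
Why: Reductive cleavage of the N-acyloxazolidinone by hydride attack at the exocyclic carbonyl; the auxiliary is recovered and no stereocentre is touched.

Step 13
Reactants: 19 (2S,3S)-2-(benzyloxy)-3-[3,4-bis(benzyloxy)phenyl]-3-(triethylsilyloxy)propan-1-ol
Product: 22 (4S,5S)-4-(benzyloxy)-5-[3,4-bis(benzyloxy)phenyl]-5-(triethylsilyloxy)pent-1-yne, via triflate 20 (not isolated), via silylalkyne 21 (not isolated)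
Conditions: Tf2O, 2,6-lutidine, CH2Cl2, −78 °C; Me3SiC≡CLi (from Me3SiC≡CH and n-BuLi), THF/DMPU, −78 → −20 °C; K2CO3, MeOH, rt
Reagents that add atoms: trimethylsilylacetylene (C#C[Si](C)(C)C)
Why: SN2 displacement of a primary triflate by a lithium acetylide followed by base-mediated C-desilylation; this adds C4a and C5 without involving either stereocentre.

Step 14
Reactants: 22 (4S,5S)-4-(benzyloxy)-5-[3,4-bis(benzyloxy)phenyl]-5-(triethylsilyloxy)pent-1-yne
Product: 25 (4S,5S)-4-(benzyloxy)-5-[3,4-bis(benzyloxy)phenyl]-5-(triethylsilyloxy)-1-(triisopropylsilyloxy)pent-1-yne, via lithium acetylide 23 (not isolated), via lithium ynolate 24 (not isolated)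
Conditions: n-BuLi (1.0 equiv), THF, −78 °C; t-BuOOLi (from t-BuOOH and LiN(SiMe3)2), THF, −78 → 0 °C; TIPSOTf, −78 → 0 °C
Reagents that add atoms: tert-butyl hydroperoxide (CC(C)(C)OO); triisopropylsilyl triflate (CC(C)[Si](OS(=O)(=O)C(F)(F)F)(C(C)C)C(C)C)
Why: Acetylide oxidation by lithium tert-butyl peroxide and O-silylation of the resulting ynolate, as in step 7; the ether and silyl ether groups are inert to these conditions.

**Key step and endgame (steps 15–19)**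

Step 15
Reactants: 13 2-{(1R,2S)-1-[3,4-bis(benzyloxy)phenyl]-2-(tert-butyldimethylsilyloxy)-3-[2,4,6-tris(benzyloxy)phenyl]propyl}-3-(triisopropylsilyloxy)cyclobut-2-en-1-one; 25 (4S,5S)-4-(benzyloxy)-5-[3,4-bis(benzyloxy)phenyl]-5-(triethylsilyloxy)-1-(triisopropylsilyloxy)pent-1-yne
Product: 27 4-{(1R,2S)-1-[3,4-bis(benzyloxy)phenyl]-2-(tert-butyldimethylsilyloxy)-3-[2,4,6-tris(benzyloxy)phenyl]propyl}-2-{(2S,3S)-2-(benzyloxy)-3-[3,4-bis(benzyloxy)phenyl]-3-(triethylsilyloxy)propyl}-3,5-bis(triisopropylsilyloxy)phenol, via vinylcyclobutenone 26 (not isolated)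
Conditions: 13 (1.0 equiv), 25 (1.3 equiv), toluene (0.3 M), argon, 80 °C then 110 °C
Reagents that add atoms: none
Why: Heating releases the strain of 13 in a four-electron electrocyclic opening to a (1-silyloxyvinyl)ketene, whose ketene carbon (future C8a) is attacked by the alkyne carbon of 25 remote from oxygen (future C4a) while the oxygen-bearing alkyne carbon (future C5) bonds to the ketene α-carbon (future C6), giving vinylcyclobutenone 26. A second four-electron opening of 26 gives a dienylketene that closes ring A by a thermally allowed disrotatory six-electron electrocyclisation (re-forming C8–C8a), and tautomerisation of the cyclohexadienone delivers the phenol with the C8a hydroxyl free. The closest known reaction type is the Danheiser benzannulation of cyclobutenones with silyloxyalkynes to resorcinol monosilyl ethers. No stereocentre is created, and the four existing ones lie outside the pericyclic array in a medium free of acid, base and metal. The only selectivity needed is regiochemical and is fixed by the polarity match of ketene and ynol ether, so C6 carries the open-chain unit, C8 carries hydrogen and O1 is the single unprotected oxygen.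

Step 16
Reactants: 27 4-{(1R,2S)-1-[3,4-bis(benzyloxy)phenyl]-2-(tert-butyldimethylsilyloxy)-3-[2,4,6-tris(benzyloxy)phenyl]propyl}-2-{(2S,3S)-2-(benzyloxy)-3-[3,4-bis(benzyloxy)phenyl]-3-(triethylsilyloxy)propyl}-3,5-bis(triisopropylsilyloxy)phenol
Product: 28 4-{(1R,2S)-1-[3,4-bis(benzyloxy)phenyl]-2-(tert-butyldimethylsilyloxy)-3-[2,4,6-tris(benzyloxy)phenyl]propyl}-2-{(2S,3S)-2-(benzyloxy)-3-[3,4-bis(benzyloxy)phenyl]-3-hydroxypropyl}-3,5-bis(triisopropylsilyloxy)phenol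
Conditions: HF·pyridine, pyridine, THF, 0 °C
Reagents that add atoms: none
Why: Chemoselective desilylation: under buffered HF·pyridine a secondary triethylsilyl ether is cleaved much faster than the tert-butyldimethylsilyl ether or the aryl triisopropylsilyl ethers, and the non-nucleophilic medium avoids solvolysis at the electron-rich benzylic carbon.

Step 17
Reactants: 28 4-{(1R,2S)-1-[3,4-bis(benzyloxy)phenyl]-2-(tert-butyldimethylsilyloxy)-3-[2,4,6-tris(benzyloxy)phenyl]propyl}-2-{(2S,3S)-2-(benzyloxy)-3-[3,4-bis(benzyloxy)phenyl]-3-hydroxypropyl}-3,5-bis(triisopropylsilyloxy)phenol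
Product: 29 (2R,3S)-3-(benzyloxy)-2-[3,4-bis(benzyloxy)phenyl]-6-{(1R,2S)-1-[3,4-bis(benzyloxy)phenyl]-2-(tert-butyldimethylsilyloxy)-3-[2,4,6-tris(benzyloxy)phenyl]propyl}-5,7-bis(triisopropylsilyloxy)chromane
Conditions: PPh3, DIAD, THF, 0 °C → rt
Reagents that add atoms: none
Why: Intramolecular Mitsunobu etherification: the C8a phenol, the only free hydroxyl besides the activated benzylic alcohol, displaces the oxyphosphonium at C2 in a 6-exo-tet SN2 reaction with inversion, turning (2S) into (2R) and giving the 2,3-trans flavan.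

Step 18
Reactants: 29 (2R,3S)-3-(benzyloxy)-2-[3,4-bis(benzyloxy)phenyl]-6-{(1R,2S)-1-[3,4-bis(benzyloxy)phenyl]-2-(tert-butyldimethylsilyloxy)-3-[2,4,6-tris(benzyloxy)phenyl]propyl}-5,7-bis(triisopropylsilyloxy)chromane
Product: 30 (2R,3S)-3-(benzyloxy)-2-[3,4-bis(benzyloxy)phenyl]-6-{(1R,2S)-1-[3,4-bis(benzyloxy)phenyl]-2-hydroxy-3-[2,4,6-tris(benzyloxy)phenyl]propyl}chromane-5,7-diol
Conditions: TBAF (6 equiv), AcOH (6 equiv), THF, 0 → 40 °C, argon
Reagents that add atoms: none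
Why: Fluoride-driven cleavage of the two aryl triisopropylsilyl ethers and the secondary tert-butyldimethylsilyl ether (Si–F bond formation), buffered so that the liberated electron-rich phenols are not exposed to strong base.

Step 19
Reactants: 30 (2R,3S)-3-(benzyloxy)-2-[3,4-bis(benzyloxy)phenyl]-6-{(1R,2S)-1-[3,4-bis(benzyloxy)phenyl]-2-hydroxy-3-[2,4,6-tris(benzyloxy)phenyl]propyl}chromane-5,7-diol
Product: 31 (2R,3S)-2-(3,4-dihydroxyphenyl)-6-[(1R,2S)-1-(3,4-dihydroxyphenyl)-2-hydroxy-3-(2,4,6-trihydroxyphenyl)propyl]chromane-3,5,7-triol (the target)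
Conditions: H2 (1 atm), Pd(OH)2/C, THF/MeOH, rt
Reagents that add atoms: none
Why: Heterogeneous hydrogenolysis of the eight benzyl ethers; the cyclic benzylic C2–O1 bond of flavan-3-ols is known to survive these mild conditions, and no stereocentre is affected.

**Compound list**

1 | 2,4,6-trihydroxybenzaldehyde | O=Cc1c(O)cc(O)cc1O | starting material
2 | 2,4,6-tris(benzyloxy)benzaldehyde | O=Cc1c(OCc2ccccc2)cc(OCc2ccccc2)cc1OCc1ccccc1 | intermediate
3 | 1,3,5-tris(benzyloxy)-2-(2-methoxyethenyl)benzene (E/Z mixture) | COC=Cc1c(OCc2ccccc2)cc(OCc2ccccc2)cc1OCc1ccccc1 | intermediate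
4 | 2-[2,4,6-tris(benzyloxy)phenyl]acetaldehyde | O=CCc1c(OCc2ccccc2)cc(OCc2ccccc2)cc1OCc1ccccc1 | intermediate
5 | 3,4-bis(benzyloxy)benzaldehyde | O=Cc1ccc(OCc2ccccc2)c(OCc2ccccc2)c1 | starting material
6 | rac-1-[3,4-bis(benzyloxy)phenyl]prop-2-yn-1-ol | OC(C#C)c1ccc(OCc2ccccc2)c(OCc2ccccc2)c1 | intermediate
7 | (R)-1-[3,4-bis(benzyloxy)phenyl]prop-2-yn-1-yl acetate | CC(=O)O[C@H](C#C)c1ccc(OCc2ccccc2)c(OCc2ccccc2)c1 | intermediate
8 | (2S,3S)-3-[3,4-bis(benzyloxy)phenyl]-1-[2,4,6-tris(benzyloxy)phenyl]pent-4-yn-2-ol | C(c1c(OCc2ccccc2)cc(OCc2ccccc2)cc1OCc1ccccc1)[C@H](O)[C@H](c1ccc(OCc2ccccc2)c(OCc2ccccc2)c1)C#C | intermediate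
9 | (3S,4S)-3-[3,4-bis(benzyloxy)phenyl]-4-(tert-butyldimethylsilyloxy)-5-[2,4,6-tris(benzyloxy)phenyl]pent-1-yne | C(c1c(OCc2ccccc2)cc(OCc2ccccc2)cc1OCc1ccccc1)[C@H](O[Si](C)(C)C(C)(C)C)[C@H](c1ccc(OCc2ccccc2)c(OCc2ccccc2)c1)C#C | intermediate
10 | lithium acetylide of 9 (lithium on the terminal alkyne carbon) | C(c1c(OCc2ccccc2)cc(OCc2ccccc2)cc1OCc1ccccc1)[C@H](O[Si](C)(C)C(C)(C)C)[C@H](c1ccc(OCc2ccccc2)c(OCc2ccccc2)c1)C#C[Li] | intermediate
11 | lithium (3R,4S)-3-[3,4-bis(benzyloxy)phenyl]-4-(tert-butyldimethylsilyloxy)-5-[2,4,6-tris(benzyloxy)phenyl]pent-1-yn-1-olate | C(c1c(OCc2ccccc2)cc(OCc2ccccc2)cc1OCc1ccccc1)[C@H](O[Si](C)(C)C(C)(C)C)[C@H](c1ccc(OCc2ccccc2)c(OCc2ccccc2)c1)C#CO[Li] | intermediate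
12 | (3R,4S)-3-[3,4-bis(benzyloxy)phenyl]-4-(tert-butyldimethylsilyloxy)-5-[2,4,6-tris(benzyloxy)phenyl]-1-(triisopropylsilyloxy)pent-1-yne | C(c1c(OCc2ccccc2)cc(OCc2ccccc2)cc1OCc1ccccc1)[C@H](O[Si](C)(C)C(C)(C)C)[C@H](c1ccc(OCc2ccccc2)c(OCc2ccccc2)c1)C#CO[Si](C(C)C)(C(C)C)C(C)C | intermediate
13 | 2-{(1R,2S)-1-[3,4-bis(benzyloxy)phenyl]-2-(tert-butyldimethylsilyloxy)-3-[2,4,6-tris(benzyloxy)phenyl]propyl}-3-(triisopropylsilyloxy)cyclobut-2-en-1-one | C(c1c(OCc2ccccc2)cc(OCc2ccccc2)cc1OCc1ccccc1)[C@H](O[Si](C)(C)C(C)(C)C)[C@H](c1ccc(OCc2ccccc2)c(OCc2ccccc2)c1)C1=C(O[Si](C(C)C)(C(C)C)C(C)C)CC1=O | intermediate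
14 | (R)-4-benzyloxazolidin-2-one | O=C1N[C@H](Cc2ccccc2)CO1 | starting material
15 | (R)-4-benzyl-3-[2-(benzyloxy)acetyl]oxazolidin-2-one | O=C(COCc1ccccc1)N1[C@H](Cc2ccccc2)COC1=O | intermediate
16 | (Z)-dibutylboron enolate of 15 (boron-bound oxygen and benzyloxy group cis) | CCCCB(CCCC)O/C(=C\OCc1ccccc1)N1[C@H](Cc2ccccc2)COC1=O | intermediate
17 | (4R)-4-benzyl-3-{(2R,3S)-2-(benzyloxy)-3-[3,4-bis(benzyloxy)phenyl]-3-hydroxypropanoyl}oxazolidin-2-one | O=C([C@H](OCc1ccccc1)[C@@H](O)c1ccc(OCc2ccccc2)c(OCc2ccccc2)c1)N1[C@H](Cc2ccccc2)COC1=O | intermediate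
18 | (4R)-4-benzyl-3-{(2R,3S)-2-(benzyloxy)-3-[3,4-bis(benzyloxy)phenyl]-3-(triethylsilyloxy)propanoyl}oxazolidin-2-one | O=C([C@H](OCc1ccccc1)[C@@H](O[Si](CC)(CC)CC)c1ccc(OCc2ccccc2)c(OCc2ccccc2)c1)N1[C@H](Cc2ccccc2)COC1=O | intermediate
19 | (2S,3S)-2-(benzyloxy)-3-[3,4-bis(benzyloxy)phenyl]-3-(triethylsilyloxy)propan-1-ol | OC[C@H](OCc1ccccc1)[C@@H](O[Si](CC)(CC)CC)c1ccc(OCc2ccccc2)c(OCc2ccccc2)c1 | intermediate
20 | (2S,3S)-2-(benzyloxy)-3-[3,4-bis(benzyloxy)phenyl]-3-(triethylsilyloxy)propyl trifluoromethanesulfonate | O=S(=O)(OC[C@H](OCc1ccccc1)[C@@H](O[Si](CC)(CC)CC)c1ccc(OCc2ccccc2)c(OCc2ccccc2)c1)C(F)(F)F | intermediate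
21 | (4S,5S)-4-(benzyloxy)-5-[3,4-bis(benzyloxy)phenyl]-5-(triethylsilyloxy)-1-(trimethylsilyl)pent-1-yne | C[Si](C)(C)C#CC[C@H](OCc1ccccc1)[C@@H](O[Si](CC)(CC)CC)c1ccc(OCc2ccccc2)c(OCc2ccccc2)c1 | intermediate
22 | (4S,5S)-4-(benzyloxy)-5-[3,4-bis(benzyloxy)phenyl]-5-(triethylsilyloxy)pent-1-yne | C#CC[C@H](OCc1ccccc1)[C@@H](O[Si](CC)(CC)CC)c1ccc(OCc2ccccc2)c(OCc2ccccc2)c1 | intermediate
23 | lithium acetylide of 22 (lithium on the terminal alkyne carbon) | [Li]C#CC[C@H](OCc1ccccc1)[C@@H](O[Si](CC)(CC)CC)c1ccc(OCc2ccccc2)c(OCc2ccccc2)c1 | intermediate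
24 | lithium (4S,5S)-4-(benzyloxy)-5-[3,4-bis(benzyloxy)phenyl]-5-(triethylsilyloxy)pent-1-yn-1-olate | [Li]OC#CC[C@H](OCc1ccccc1)[C@@H](O[Si](CC)(CC)CC)c1ccc(OCc2ccccc2)c(OCc2ccccc2)c1 | intermediate
25 | (4S,5S)-4-(benzyloxy)-5-[3,4-bis(benzyloxy)phenyl]-5-(triethylsilyloxy)-1-(triisopropylsilyloxy)pent-1-yne | CC(C)[Si](C(C)C)(C(C)C)OC#CC[C@H](OCc1ccccc1)[C@@H](O[Si](CC)(CC)CC)c1ccc(OCc2ccccc2)c(OCc2ccccc2)c1 | intermediate
26 | 4-{(1R,2S)-1-[3,4-bis(benzyloxy)phenyl]-2-(tert-butyldimethylsilyloxy)-3-[2,4,6-tris(benzyloxy)phenyl]propyl}-2-{(2S,3S)-2-(benzyloxy)-3-[3,4-bis(benzyloxy)phenyl]-3-(triethylsilyloxy)propyl}-3-(triisopropylsilyloxy)-4-[1-(triisopropylsilyloxy)ethenyl]cyclobut-2-en-1-one (both configurations at the ring quaternary carbon) | C(c1c(OCc2ccccc2)cc(OCc2ccccc2)cc1OCc1ccccc1)[C@H](O[Si](C)(C)C(C)(C)C)[C@H](c1ccc(OCc2ccccc2)c(OCc2ccccc2)c1)C1(C(O[Si](C(C)C)(C(C)C)C(C)C)=C)C(=O)C(C[C@H](OCc2ccccc2)[C@@H](O[Si](CC)(CC)CC)c2ccc(OCc3ccccc3)c(OCc3ccccc3)c2)=C1O[Si](C(C)C)(C(C)C)C(C)C | intermediate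
27 | 4-{(1R,2S)-1-[3,4-bis(benzyloxy)phenyl]-2-(tert-butyldimethylsilyloxy)-3-[2,4,6-tris(benzyloxy)phenyl]propyl}-2-{(2S,3S)-2-(benzyloxy)-3-[3,4-bis(benzyloxy)phenyl]-3-(triethylsilyloxy)propyl}-3,5-bis(triisopropylsilyloxy)phenol | C(c1c(OCc2ccccc2)cc(OCc2ccccc2)cc1OCc1ccccc1)[C@H](O[Si](C)(C)C(C)(C)C)[C@H](c1ccc(OCc2ccccc2)c(OCc2ccccc2)c1)c1c(O[Si](C(C)C)(C(C)C)C(C)C)cc(O)c(C[C@H](OCc2ccccc2)[C@@H](O[Si](CC)(CC)CC)c2ccc(OCc3ccccc3)c(OCc3ccccc3)c2)c1O[Si](C(C)C)(C(C)C)C(C)C | intermediate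
28 | 4-{(1R,2S)-1-[3,4-bis(benzyloxy)phenyl]-2-(tert-butyldimethylsilyloxy)-3-[2,4,6-tris(benzyloxy)phenyl]propyl}-2-{(2S,3S)-2-(benzyloxy)-3-[3,4-bis(benzyloxy)phenyl]-3-hydroxypropyl}-3,5-bis(triisopropylsilyloxy)phenol | C(c1c(OCc2ccccc2)cc(OCc2ccccc2)cc1OCc1ccccc1)[C@H](O[Si](C)(C)C(C)(C)C)[C@H](c1ccc(OCc2ccccc2)c(OCc2ccccc2)c1)c1c(O[Si](C(C)C)(C(C)C)C(C)C)cc(O)c(C[C@H](OCc2ccccc2)[C@@H](O)c2ccc(OCc3ccccc3)c(OCc3ccccc3)c2)c1O[Si](C(C)C)(C(C)C)C(C)C | intermediate
29 | (2R,3S)-3-(benzyloxy)-2-[3,4-bis(benzyloxy)phenyl]-6-{(1R,2S)-1-[3,4-bis(benzyloxy)phenyl]-2-(tert-butyldimethylsilyloxy)-3-[2,4,6-tris(benzyloxy)phenyl]propyl}-5,7-bis(triisopropylsilyloxy)chromane | C(c1c(OCc2ccccc2)cc(OCc2ccccc2)cc1OCc1ccccc1)[C@H](O[Si](C)(C)C(C)(C)C)[C@H](c1ccc(OCc2ccccc2)c(OCc2ccccc2)c1)c1c(O[Si](C(C)C)(C(C)C)C(C)C)cc2c(c1O[Si](C(C)C)(C(C)C)C(C)C)C[C@H](OCc1ccccc1)[C@@H](c1ccc(OCc3ccccc3)c(OCc3ccccc3)c1)O2 | intermediate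
30 | (2R,3S)-3-(benzyloxy)-2-[3,4-bis(benzyloxy)phenyl]-6-{(1R,2S)-1-[3,4-bis(benzyloxy)phenyl]-2-hydroxy-3-[2,4,6-tris(benzyloxy)phenyl]propyl}chromane-5,7-diol | C(c1c(OCc2ccccc2)cc(OCc2ccccc2)cc1OCc1ccccc1)[C@H](O)[C@H](c1ccc(OCc2ccccc2)c(OCc2ccccc2)c1)c1c(O)cc2c(c1O)C[C@H](OCc1ccccc1)[C@@H](c1ccc(OCc3ccccc3)c(OCc3ccccc3)c1)O2 | intermediate
31 | (2R,3S)-2-(3,4-dihydroxyphenyl)-6-[(1R,2S)-1-(3,4-dihydroxyphenyl)-2-hydroxy-3-(2,4,6-trihydroxyphenyl)propyl]chromane-3,5,7-triol (the target natural product) | Oc1cc(O)c(C[C@H](O)[C@H](c2ccc(O)c(O)c2)c2c(O)cc3c(c2O)C[C@H](O)[C@@H](c2ccc(O)c(O)c2)O3)c(O)c1 | target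

**Totals and risks**

Total step count: 19 steps. Longest linear sequence: 11 steps (steps 1, 2, 5, 6, 7, 8, 15, 16, 17, 18 and 19; the branches through steps 3–4 and through steps 9–14 are equally long).

Steps most likely to fail:

1. Step 15 (key step). The [2+2] union of the hindered vinylketene with the branched ynol ether may be slower than vinylketene dimerisation or acylation of the freshly formed phenol by the ketene. The fallback sets out from 22 and 12 and comes back at 27, with the partners re-assigned so that the unhindered parent ynol ether is used. Hydroboration of 22 (Cy2BH, THF, 0 °C; NaBO3·4H2O) should give (4S,5S)-4-(benzyloxy)-5-[3,4-bis(benzyloxy)phenyl]-5-(triethylsilyloxy)pentanal F1. Pinnick oxidation (NaClO2, NaH2PO4, 2-methylbut-2-ene, t-BuOH/H2O) should give the corresponding pentanoic acid F2, and 1-chloro-N,N,2-trimethylprop-1-en-1-amine (CH2Cl2, 0 °C) should turn it into the pentanoyl chloride F3. Slow addition of F3 to Et3N and 12 generates the aldoketene (4S,5S)-4-(benzyloxy)-5-[3,4-bis(benzyloxy)phenyl]-5-(triethylsilyloxy)pent-1-en-1-one F4, which should add to 12 in the same [2+2] sense to give the 2,4-disubstituted 3-(triisopropylsilyloxy)cyclobutenone F5. Heating F5 with (triisopropylsilyloxy)ethyne (C#CO[Si](C(C)C)(C(C)C)C(C)C) in toluene forms C8a–C8 and C6–C7 instead; the sp3 ring carbon of the cyclobutenone now becomes C4a, so the same phenol 27 should result.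

2. Step 5. Enantiomeric purity may be lost by racemisation of the aryl-substituted allenylpalladium or allenylzinc before it is trapped; enolisation of 4 may also lower conversion. The fallback sets out from 8 of insufficient enantiomeric purity and comes back at 8, replacing chirality transfer by classical resolution. Esterification with (S)-2-methoxy-2-phenylacetic acid (DCC, DMAP, CH2Cl2) gives (2S,3S)-3-[3,4-bis(benzyloxy)phenyl]-1-[2,4,6-tris(benzyloxy)phenyl]pent-4-yn-2-yl (S)-2-methoxy-2-phenylacetate F6, which is separated from the ester of the antipode by chromatography or crystallisation; i-Bu2AlH (CH2Cl2, −78 °C) then releases 8.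

3. Step 17. The electron-rich benzylic oxyphosphonium may ionise, eroding the inversion, or β-elimination toward the enol ether may compete. The fallback sets out from 28 and comes back at 29, and makes no new compound (F0). The benzylic cation is generated on purpose (BF3·OEt2, catalytic, CH2Cl2, −40 °C) and captured by the C8a hydroxyl through a half-chair with the C2 aryl and C3 benzyloxy groups both pseudo-equatorial, which should favour the same 2,3-trans flavan whatever the configuration at C2.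

Further compounds
F1 | step 15 | (4S,5S)-4-(benzyloxy)-5-[3,4-bis(benzyloxy)phenyl]-5-(triethylsilyloxy)pentanal | O=CCC[C@H](OCc1ccccc1)[C@@H](O[Si](CC)(CC)CC)c1ccc(OCc2ccccc2)c(OCc2ccccc2)c1
F2 | step 15 | (4S,5S)-4-(benzyloxy)-5-[3,4-bis(benzyloxy)phenyl]-5-(triethylsilyloxy)pentanoic acid | OC(=O)CC[C@H](OCc1ccccc1)[C@@H](O[Si](CC)(CC)CC)c1ccc(OCc2ccccc2)c(OCc2ccccc2)c1
F3 | step 15 | (4S,5S)-4-(benzyloxy)-5-[3,4-bis(benzyloxy)phenyl]-5-(triethylsilyloxy)pentanoyl chloride | ClC(=O)CC[C@H](OCc1ccccc1)[C@@H](O[Si](CC)(CC)CC)c1ccc(OCc2ccccc2)c(OCc2ccccc2)c1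
F4 | step 15 | (4S,5S)-4-(benzyloxy)-5-[3,4-bis(benzyloxy)phenyl]-5-(triethylsilyloxy)pent-1-en-1-one (aldoketene) | O=C=CC[C@H](OCc1ccccc1)[C@@H](O[Si](CC)(CC)CC)c1ccc(OCc2ccccc2)c(OCc2ccccc2)c1
F5 | step 15 | 2-{(1R,2S)-1-[3,4-bis(benzyloxy)phenyl]-2-(tert-butyldimethylsilyloxy)-3-[2,4,6-tris(benzyloxy)phenyl]propyl}-4-{(2S,3S)-2-(benzyloxy)-3-[3,4-bis(benzyloxy)phenyl]-3-(triethylsilyloxy)propyl}-3-(triisopropylsilyloxy)cyclobut-2-en-1-one (both configurations at the sp3 ring carbon) | C(c1c(OCc2ccccc2)cc(OCc2ccccc2)cc1OCc1ccccc1)[C@H](O[Si](C)(C)C(C)(C)C)[C@H](c1ccc(OCc2ccccc2)c(OCc2ccccc2)c1)C1=C(O[Si](C(C)C)(C(C)C)C(C)C)C(C[C@H](OCc2ccccc2)[C@@H](O[Si](CC)(CC)CC)c2ccc(OCc3ccccc3)c(OCc3ccccc3)c2)C1=O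
F6 | step 5 | (2S,3S)-3-[3,4-bis(benzyloxy)phenyl]-1-[2,4,6-tris(benzyloxy)phenyl]pent-4-yn-2-yl (S)-2-methoxy-2-phenylacetate | C(c1c(OCc2ccccc2)cc(OCc2ccccc2)cc1OCc1ccccc1)[C@H](OC(=O)[C@@H](OC)c1ccccc1)[C@H](c1ccc(OCc2ccccc2)c(OCc2ccccc2)c1)C#C
F0 | step 17 | none | none
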